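**Retrosynthetic overview**

1. Target 13 comes from its bis-silyl ether 12 by removing the two aryl silyl ethers.
2. Key cut: the aryl–C3 bond of 12. The 4-silyloxyphenyl group is the nucleophile (diarylcuprate 11). The α-carbon of the methyl ester is the electrophile, an ester α-cation (enolonium) equivalent held as the ring C–O carbon of cis β-lactone 8. Both carbons are nucleophilic in their usual roles (ester enolate carbon, para carbon of a phenol).
3. SN2 inversion at that carbon turns cis-8 into the anti (2S,3S) half-ester. The leaving carboxylate becomes the free acid and the methyl ester is already in place.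
4. Lactone 8 comes from a catalytic asymmetric ketene–aldehyde [2+2] of ketene 7 (from 3-(4-hydroxyphenyl)propanoic acid 1 by ortho-prenylation, silylation and acid chloride formation) with methyl glyoxylate 5. Both stereocentres are set here.
5. Rings: both benzene rings are bought. The only ring made is the oxetan-2-one of 8 (step 3), and it is opened again in step 4.

Assumption: O-trimethylsilylquinidine is taken to give the (2S,3S) enantiomer of cis lactone 8 (S at the ketene-derived carbon); if the sense proves opposite, the quinine-derived pseudo-enantiomer is used and nothing else changes.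

TBS = tert-butyldimethylsilyl throughout.

**Route**

Step 1
Reactants: 1 3-(4-hydroxyphenyl)propanoic acid; 2 1-bromo-3-methylbut-2-ene (prenyl bromide)
Product: 3 3-[4-hydroxy-3-(3-methylbut-2-en-1-yl)phenyl]propanoic acid
Conditions: 2 (1.1 equiv), KOH (2.2 equiv), H2O, 0 °C to rt, 16 h; then 1 M HCl to pH 2
Reagents that add atoms: none
Why: Ortho C-alkylation of an ambident phenoxide in water, where hydrogen bonding to the phenoxide oxygen and the blocked para position direct SN2 attack of the ortho carbon on the primary allylic bromide while the carboxylate is a poor nucleophile; no stereocentre is formed.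

Step 2
Reactants: 3 3-[4-hydroxy-3-(3-methylbut-2-en-1-yl)phenyl]propanoic acid
Product: 4 TBS 3-[4-(TBSO)-3-(3-methylbut-2-en-1-yl)phenyl]propanoate (silyl ester and aryl silyl ether)
Conditions: TBSCl (2.4 equiv), imidazole (5 equiv), DMF, rt; pentane extraction, used crude
Reagents that add atoms: tert-butyl(chloro)dimethylsilane (TBSCl), CC(C)(C)[Si](C)(C)Cl
Why: Standard imidazole-promoted silylation caps the phenol and the acid together, and the silyl ester is chosen because it goes to the acid chloride without free HCl; no stereocentre is formed.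

Step 3
Reactants: 4 TBS 3-[4-(TBSO)-3-(3-methylbut-2-en-1-yl)phenyl]propanoate; 5 methyl glyoxylate (methyl 2-oxoacetate, freshly distilled)
Product: 8 methyl (2S,3S)-3-{[4-(TBSO)-3-(3-methylbut-2-en-1-yl)phenyl]methyl}-4-oxooxetane-2-carboxylate (cis lactone), via acid chloride 6 (not isolated), via ketene 7 (not isolated)
Conditions: (COCl)2 (1.1 equiv), DMF (2 mol%), CH2Cl2, 0 °C to rt, evaporate; then add over 2 h to 5 (2 equiv), O-trimethylsilylquinidine (15 mol%), LiClO4 (1.5 equiv), iPr2NEt (2.5 equiv), CH2Cl2/Et2O 2:1, −78 °C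
Reagents that add atoms: none
Why: Neutral silyl ester to acid chloride conversion, then a catalytic asymmetric ketene–aldehyde [2+2] cycloaddition (Wynberg-type acyl halide–aldehyde cyclocondensation) in which the alkaloid-bound Z-ammonium enolate of ketene 7 adds to the lithium-activated glyoxylate through a closed chair-like transition state, so both stereocentres are set at once, cis on the ring, with the quinidine-derived catalyst fixing S at the ketene-derived carbon.

Step 4
Reactants: 8 methyl (2S,3S)-3-{[4-(TBSO)-3-(3-methylbut-2-en-1-yl)phenyl]methyl}-4-oxooxetane-2-carboxylate; 9 (4-bromophenoxy)(tert-butyl)dimethylsilane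
Product: 12 (2S,3S)-2-{[4-(TBSO)-3-(3-methylbut-2-en-1-yl)phenyl]methyl}-3-[4-(TBSO)phenyl]-4-methoxy-4-oxobutanoic acid, via aryl Grignard reagent 10 (not isolated), via magnesium diarylcuprate 11 (not isolated)
Conditions: 9 (3.2 equiv), Mg, THF, rt; CuBr·SMe2 (1.6 equiv), THF/Me2S 4:1, −40 °C; then 8, −78 to −30 °C, 3 h; aq. NH4Cl, citric acid to pH 3
Reagents that add atoms: none
Why: Proposed new method: the soft diarylcuprate attacks C2 of the oxetanone (the strained C–O carbon that is also the α-carbon of the methyl ester, so an ester α-cation equivalent) in an SN2 alkyl–oxygen opening, helped by ring strain and by the adjacent ester lowering the C–O σ* level, passing through a trivalent copper intermediate that eliminates reductively with retention for net inversion, so the aryl-bearing centre of 12 is set by inversion of cis-8 while the benzyl-bearing centre is untouched and the leaving carboxylate is the free acid; the closest known reaction types are cuprate openings of β-lactones at the β-carbon with inversion and cuprate displacements of α-sulfonyloxy esters with inversion.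

Step 5
Reactants: 12 (2S,3S)-2-{[4-(TBSO)-3-(3-methylbut-2-en-1-yl)phenyl]methyl}-3-[4-(TBSO)phenyl]-4-methoxy-4-oxobutanoic acid
Product: 13 Asperteretal G2, (2S,3S)-2-{[4-hydroxy-3-(3-methylbut-2-en-1-yl)phenyl]methyl}-3-(4-hydroxyphenyl)-4-methoxy-4-oxobutanoic acid
Conditions: KHF2 (6 equiv), MeOH, rt to 40 °C
Reagents that add atoms: none
Why: Fluoride cleavage of both aryl silyl ethers with mildly acidic KHF2, which avoids base epimerisation of the α-aryl ester centre and acid-induced chroman formation from the ortho-prenyl phenol; no stereocentre is touched.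

**Compound list**

1 | 3-(4-hydroxyphenyl)propanoic acid | OC(=O)CCc1ccc(O)cc1 | starting material
2 | 1-bromo-3-methylbut-2-ene (prenyl bromide) | CC(C)=CCBr | starting material
3 | 3-[4-hydroxy-3-(3-methylbut-2-en-1-yl)phenyl]propanoic acid | CC(C)=CCc1cc(CCC(=O)O)ccc1O | intermediate
4 | TBS 3-[4-(TBSO)-3-(3-methylbut-2-en-1-yl)phenyl]propanoate | CC(C)=CCc1cc(CCC(=O)O[Si](C)(C)C(C)(C)C)ccc1O[Si](C)(C)C(C)(C)C | intermediate
5 | methyl glyoxylate (methyl 2-oxoacetate) | COC(=O)C=O | starting material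
6 | 3-[4-(TBSO)-3-(3-methylbut-2-en-1-yl)phenyl]propanoyl chloride | CC(C)=CCc1cc(CCC(=O)Cl)ccc1O[Si](C)(C)C(C)(C)C | intermediate (not isolated)
7 | 3-[4-(TBSO)-3-(3-methylbut-2-en-1-yl)phenyl]prop-1-en-1-one (monosubstituted ketene) | CC(C)=CCc1cc(CC=C=O)ccc1O[Si](C)(C)C(C)(C)C | intermediate (not isolated)
8 | methyl (2S,3S)-3-{[4-(TBSO)-3-(3-methylbut-2-en-1-yl)phenyl]methyl}-4-oxooxetane-2-carboxylate (cis) | COC(=O)[C@H]1OC(=O)[C@H]1Cc1ccc(O[Si](C)(C)C(C)(C)C)c(CC=C(C)C)c1 | intermediate
9 | (4-bromophenoxy)(tert-butyl)dimethylsilane | CC(C)(C)[Si](C)(C)Oc1ccc(Br)cc1 | starting material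
10 | [4-(TBSO)phenyl]magnesium bromide | CC(C)(C)[Si](C)(C)Oc1ccc([Mg]Br)cc1 | intermediate (not isolated)
11 | bromomagnesium bis[4-(TBSO)phenyl]cuprate (Ar2CuMgBr; Ar = 4-TBSO-C6H4) | CC(C)(C)[Si](C)(C)Oc1ccc([Cu-]c2ccc(O[Si](C)(C)C(C)(C)C)cc2)cc1.[Mg+]Br | intermediate (not isolated)
12 | (2S,3S)-2-{[4-(TBSO)-3-(3-methylbut-2-en-1-yl)phenyl]methyl}-3-[4-(TBSO)phenyl]-4-methoxy-4-oxobutanoic acid | COC(=O)[C@H](c1ccc(O[Si](C)(C)C(C)(C)C)cc1)[C@H](Cc1ccc(O[Si](C)(C)C(C)(C)C)c(CC=C(C)C)c1)C(=O)O | intermediate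
13 | Asperteretal G2, (2S,3S)-2-{[4-hydroxy-3-(3-methylbut-2-en-1-yl)phenyl]methyl}-3-(4-hydroxyphenyl)-4-methoxy-4-oxobutanoic acid | COC(=O)[C@H](c1ccc(O)cc1)[C@H](Cc1ccc(O)c(CC=C(C)C)c1)C(=O)O | target

**Step count and risks**

Total steps: 5. Longest linear sequence: 5 (1 → 3 → 4 → 8 → 12 → 13).

Steps most likely to fail:

Step 4 (key arylation). The cuprate may reduce the α-acyloxy ester by electron transfer, add to the lactone carbonyl, or erode the aryl-bearing centre. The fallback sets out from lactone 8 and returns at acid 12. Acyl–oxygen opening of 8 with allyl alcohol and catalytic DMAP in CH2Cl2 gives the syn hydroxy diester 4-methyl 1-(prop-2-en-1-yl) (2S,3S)-2-{[4-(TBSO)-3-(3-methylbut-2-en-1-yl)phenyl]methyl}-3-hydroxybutanedioate F1. Tf2O and 2,6-lutidine at −78 °C convert it into 4-methyl 1-(prop-2-en-1-yl) (2S,3S)-2-{[4-(TBSO)-3-(3-methylbut-2-en-1-yl)phenyl]methyl}-3-{[(trifluoromethyl)sulfonyl]oxy}butanedioate F2. This open-chain α-triflyloxy ester, a substrate class with precedent for cuprate substitution with inversion, is displaced by cuprate 11 at −78 °C to give 4-methyl 1-(prop-2-en-1-yl) (2S,3S)-2-{[4-(TBSO)-3-(3-methylbut-2-en-1-yl)phenyl]methyl}-3-[4-(TBSO)phenyl]butanedioate F3. Pd(PPh3)4 (zerovalent palladium) with morpholine removes the allyl ester and gives 12.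

Step 3 (cycloaddition with glyoxylate). Glyoxylate is an unusual, easily oligomerised aldehyde partner, and the cis ratio or ee may be poor. The fallback sets out from acid chloride 6 and returns at lactone 8. Acylation of lithiated (S)-4-benzyl-1,3-oxazolidin-2-one (n-BuLi, THF, −78 °C) with 6 gives (4S)-4-benzyl-3-{3-[4-(TBSO)-3-(3-methylbut-2-en-1-yl)phenyl]propanoyl}-1,3-oxazolidin-2-one F4. Its boron enolate (Bu2BOTf, iPr2NEt, CH2Cl2, −78 °C) adds to methyl glyoxylate 5 in an Evans syn aldol reaction to give methyl (2S,3S)-3-{[(4S)-4-benzyl-2-oxo-1,3-oxazolidin-3-yl]carbonyl}-2-hydroxy-4-[4-(TBSO)-3-(3-methylbut-2-en-1-yl)phenyl]butanoate F5. Brief treatment with LiOH/H2O2 in THF/H2O at 0 °C frees (2S,3S)-2-{[4-(TBSO)-3-(3-methylbut-2-en-1-yl)phenyl]methyl}-3-hydroxy-4-methoxy-4-oxobutanoic acid F6. Carboxyl-activating lactonisation (PhSO2Cl, pyridine, 0 °C), with retention at both centres, gives 8.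

Step 1 (direct ortho-prenylation). Expect a modest yield, with O-prenyl and diprenyl by-products and recovered 1. The fallback sets out from acid 1 and returns at acid 3. Double allylation (allyl bromide, K2CO3, acetone, reflux) gives prop-2-en-1-yl 3-[4-(prop-2-en-1-yloxy)phenyl]propanoate F7. Aromatic Claisen rearrangement (neat, 200 °C) gives prop-2-en-1-yl 3-[4-hydroxy-3-(prop-2-en-1-yl)phenyl]propanoate F8 with the allyl group ortho to the phenol only. Saponification (LiOH, THF/H2O) gives 3-[4-hydroxy-3-(prop-2-en-1-yl)phenyl]propanoic acid F9. Cross-metathesis with 2-methylbut-2-ene (second-generation Grubbs catalyst, 5 mol%, CH2Cl2, 40 °C) converts the allyl group into the prenyl group and gives 3.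

**Further compounds**

F1 | step 4 | 4-methyl 1-(prop-2-en-1-yl) (2S,3S)-2-{[4-(TBSO)-3-(3-methylbut-2-en-1-yl)phenyl]methyl}-3-hydroxybutanedioate | COC(=O)[C@@H](O)[C@H](Cc1ccc(O[Si](C)(C)C(C)(C)C)c(CC=C(C)C)c1)C(=O)OCC=C
F2 | step 4 | 4-methyl 1-(prop-2-en-1-yl) (2S,3S)-2-{[4-(TBSO)-3-(3-methylbut-2-en-1-yl)phenyl]methyl}-3-{[(trifluoromethyl)sulfonyl]oxy}butanedioate | COC(=O)[C@@H](OS(=O)(=O)C(F)(F)F)[C@H](Cc1ccc(O[Si](C)(C)C(C)(C)C)c(CC=C(C)C)c1)C(=O)OCC=C
F3 | step 4 | 4-methyl 1-(prop-2-en-1-yl) (2S,3S)-2-{[4-(TBSO)-3-(3-methylbut-2-en-1-yl)phenyl]methyl}-3-[4-(TBSO)phenyl]butanedioate | COC(=O)[C@H](c1ccc(O[Si](C)(C)C(C)(C)C)cc1)[C@H](Cc1ccc(O[Si](C)(C)C(C)(C)C)c(CC=C(C)C)c1)C(=O)OCC=C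
F4 | step 3 | (4S)-4-benzyl-3-{3-[4-(TBSO)-3-(3-methylbut-2-en-1-yl)phenyl]propanoyl}-1,3-oxazolidin-2-one | O=C(CCc1ccc(O[Si](C)(C)C(C)(C)C)c(CC=C(C)C)c1)N1[C@@H](Cc2ccccc2)COC1=O
F5 | step 3 | methyl (2S,3S)-3-{[(4S)-4-benzyl-2-oxo-1,3-oxazolidin-3-yl]carbonyl}-2-hydroxy-4-[4-(TBSO)-3-(3-methylbut-2-en-1-yl)phenyl]butanoate | COC(=O)[C@@H](O)[C@H](Cc1ccc(O[Si](C)(C)C(C)(C)C)c(CC=C(C)C)c1)C(=O)N1[C@@H](Cc2ccccc2)COC1=O
F6 | step 3 | (2S,3S)-2-{[4-(TBSO)-3-(3-methylbut-2-en-1-yl)phenyl]methyl}-3-hydroxy-4-methoxy-4-oxobutanoic acid | COC(=O)[C@@H](O)[C@H](Cc1ccc(O[Si](C)(C)C(C)(C)C)c(CC=C(C)C)c1)C(=O)O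
F7 | step 1 | prop-2-en-1-yl 3-[4-(prop-2-en-1-yloxy)phenyl]propanoate | C=CCOC(=O)CCc1ccc(OCC=C)cc1
F8 | step 1 | prop-2-en-1-yl 3-[4-hydroxy-3-(prop-2-en-1-yl)phenyl]propanoate | C=CCOC(=O)CCc1ccc(O)c(CC=C)c1
F9 | step 1 | 3-[4-hydroxy-3-(prop-2-en-1-yl)phenyl]propanoic acid | OC(=O)CCc1ccc(O)c(CC=C)c1
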